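**Retrosynthetic overview**
1. GA93 (the target gibberellin) ⇒ 1β-hydroxy-GA5 by 1β-OH-directed β-epoxidation of C2=C3 (the oxirane is made last and sets C-2 and C-3).
2. 1β-Hydroxy-GA5 ⇒ gibberellic acid 3β-mesylate by a syn-SN2' oxygen transfer to C-1 (key C1–O bond; sets C-1 and moves the alkene to C2=C3).
3. The mesylate ⇒ gibberellic acid (GA3) by sulfonylation of its only secondary alcohol.
4. Ring order: rings A–D and the γ-lactone come intact from GA3; the oxirane is the only ring formed.

Assumption: gibberellic acid (GA3), a bulk fermentation product, is taken as a cheap commercial starting material; it supplies C-4, C-5, C-6, C-8, C-9, C-10 and C-13 with the configuration of the target.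
Convention: β is the face of ring A opposite the 19,10-lactone bridge (the face of H-5 and of the 18-methyl group).

**Step 1**
Reactants: 1 gibberellic acid (GA3)
Product: 3 gibberellic acid 3β-O-methanesulfonate, via mixed anhydride 2 (not isolated)
Conditions: MsCl (2.5 equiv), pyridine, 0 °C, 3 h; then H2O, 0 °C, 30 min; pH 3 extraction, used crude
Reagents that add atoms: methanesulfonyl chloride CS(=O)(=O)Cl; water O
Why: O-sulfonylation of the only secondary alcohol (the bridgehead tertiary 13-OH does not react with MsCl/pyridine) leaves the C3–O bond untouched, so C-3 stays β; the 7-acid is activated in passing as mixed anhydride 2, which the water quench cleaves back to the acid.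

**Step 2**
Reactants: 3 gibberellic acid 3β-O-methanesulfonate
Product: 5 1β-hydroxy-GA5, via nitrite ester 4 (not isolated)
Conditions: n-Bu4NNO2 (4 equiv), 2,6-lutidine (1.1 equiv), MeCN, 40 °C; then pH 4 phosphate buffer, EtOAc
Reagents that add atoms: tetrabutylammonium nitrite CCCC[N+](CCCC)(CCCC)CCCC.[O-]N=O
Why: Proposed new method: nitrite-mediated syn-SN2' hydroxylation of a bridged allylic sulfonate; direct SN2 at C-3 would need backside (α) attack at a neopentyl carbon under the lactone bridge, and β-elimination is impossible (C-2 is vinylic, C-4 quaternary), so nitrite oxygen should add to C-1 on the open β face as the pseudo-axial β-mesylate leaves and the alkene shifts to C2=C3, which sets the 1β C–O bond irreversibly, and nitrite ester 4 hydrolyses on work-up; the closest known reactions are the nitrite displacement of secondary sulfonates to give alcohols (Lattrell–Dax-type SN2) and syn-SN2' halide substitution of cyclohexenyl sulfonates.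

**Step 3**
Reactants: 5 1β-hydroxy-GA5
Product: 6 GA93
Conditions: VO(acac)2 (5 mol %), t-BuOOH (1.05 equiv, decane solution), CH2Cl2–THF (4:1), 0 °C to rt
Reagents that add atoms: tert-butyl hydroperoxide CC(C)(C)OO
Why: Hydroxyl-directed epoxidation (Sharpless–Michaelson type): the pseudo-axial secondary 1β-alkoxide binds pentavalent vanadium and delivers oxygen to the β face of C2=C3 (the α face is also blocked by the lactone bridge), which sets C-2 and C-3 cis to the 1β-OH; the hindered bridgehead 13-alkoxide should exchange onto vanadium more slowly and sits close to the plane of the 16-ene (a poor delivery geometry), and the oxidant is limiting, so the 16-ene should survive.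

**Compound list**
1 | gibberellic acid (GA3): 3β,13-dihydroxy-1,16-diene-7-oic acid with 19,10-lactone | C=C1C[C@]23C[C@@]1(O)CC[C@H]2[C@@]12OC(=O)[C@@](C)([C@H]1[C@@H]3C(=O)O)[C@@H](O)C=C2 | starting material
2 | 3β-O-mesyl gibberellic acid 7-carboxylic methanesulfonic mixed anhydride | C=C1C[C@]23C[C@@]1(O)CC[C@H]2[C@@]12OC(=O)[C@@](C)([C@H]1[C@@H]3C(=O)OS(C)(=O)=O)[C@@H](OS(C)(=O)=O)C=C2 | intermediate
3 | gibberellic acid 3β-O-methanesulfonate (free 7-acid, 1-ene, 13-OH) | C=C1C[C@]23C[C@@]1(O)CC[C@H]2[C@@]12OC(=O)[C@@](C)([C@H]1[C@@H]3C(=O)O)[C@@H](OS(C)(=O)=O)C=C2 | intermediate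
4 | 1β-nitrite ester of 5 (1β-O–N=O, 2-ene) | C=C1C[C@]23C[C@@]1(O)CC[C@H]2[C@@]12OC(=O)[C@@](C)([C@H]1[C@@H]3C(=O)O)C=C[C@H]2ON=O | intermediate
5 | 1β-hydroxy-GA5: 1β,13-dihydroxy-2,16-diene-7-oic acid with 19,10-lactone | C=C1C[C@]23C[C@@]1(O)CC[C@H]2[C@@]12OC(=O)[C@@](C)([C@H]1[C@@H]3C(=O)O)C=C[C@H]2O | intermediate
6 | GA93: 2β,3β-epoxy-1β,13-dihydroxy-16-ene-7-oic acid with 19,10-lactone | C=C1C[C@]23C[C@@]1(O)CC[C@H]2[C@@]12OC(=O)[C@@](C)([C@H]1[C@@H]3C(=O)O)[C@H]1O[C@H]1[C@H]2O | target

**Total step count:** 3. **Longest linear sequence:** 3 steps (1 → 3 → 5 → 6).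

**Steps most likely to fail**

Step 2 (the new method; direct SN2 at C-3 giving the 3-epimer or N-attack by nitrite are the main risks). The fallback uses known chemistry, sets out from 1 and returns at 5. Allylic oxidation of 1 with activated MnO2 (acetone, rt) gives the enone 3-dehydrogibberellic acid F1. Nucleophilic (Weitz–Scheffer) epoxidation with t-BuOOH and DBU (THF, 0 °C) attacks the open β face and gives the 1β,2β-epoxy-3-ketone F2, which already carries the 1β C–O bond. Wharton transposition (N2H4·H2O, cat. AcOH, MeOH, 0 °C, under argon) then proceeds through the epoxy hydrazone F3, opening the oxirane with loss of nitrogen to give 5.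

Step 3 (competing epoxidation of the 16-ene directed by the 13-OH, or over-oxidation).

Step 1 (side reactions of the activated 7-acid, or loss of the labile allylic mesylate on handling). The fallback sets out from 1 and returns at 5, bypassing 3. A catalytic suprafacial 1,3-hydroxyl shift with Ph3SiOReO3 (3 mol %, THF–Et2O, −20 °C) runs through the allylic perrhenate ester of gibberellic acid F4 and, after [3,3] shift, the 1β-perrhenate ester of the transposed alcohol F5. It gives an equilibrium mixture of 1 and 5; the ratio is unknown, so 5 is separated and 1 recycled.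

**Further compounds**
F1 | step 2 | 3-dehydrogibberellic acid (3-oxo-1-ene) | C=C1C[C@]23C[C@@]1(O)CC[C@H]2[C@@]12OC(=O)[C@@](C)([C@H]1[C@@H]3C(=O)O)C(=O)C=C2
F2 | step 2 | 1β,2β-epoxy-3-oxo derivative of gibberellic acid | C=C1C[C@]23C[C@@]1(O)CC[C@H]2[C@@]12OC(=O)[C@@](C)([C@H]1[C@@H]3C(=O)O)C(=O)[C@H]1O[C@H]12
F3 | step 2 | hydrazone of the 1β,2β-epoxy-3-ketone | C=C1C[C@]23C[C@@]1(O)CC[C@H]2[C@@]12OC(=O)[C@@](C)([C@H]1[C@@H]3C(=O)O)C(=NN)[C@H]1O[C@H]12
F4 | step 1 | gibberellic acid 3β-O-perrhenate ester | C=C1C[C@]23C[C@@]1(O)CC[C@H]2[C@@]12OC(=O)[C@@](C)([C@H]1[C@@H]3C(=O)O)[C@@H](O[Re](=O)(=O)=O)C=C2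
F5 | step 1 | 1β-O-perrhenate ester of 5 | C=C1C[C@]23C[C@@]1(O)CC[C@H]2[C@@]12OC(=O)[C@@](C)([C@H]1[C@@H]3C(=O)O)C=C[C@H]2O[Re](=O)(=O)=O
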